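**Retrosynthetic overview**
1. Salternamide E 27 ⇐ tert-butyl ester 26 ⇐ amido ketone 25 by E1cB loss of benzyl alcohol (makes C2=C3 and erases the purchased ring stereocentre once it has done its work).
2. 25 ⇐ bicyclic N-acyl-1,2-oxazine 24 (N–O cleavage) ⇐ key step: acylnitroso hetero-Diels–Alder of 23 (from side-chain hydroxamic acid 11) with 2-silyloxy diene 22, forming C2–N and C5–O together.
3. 22 ⇐ enone 21 ⇐ ring-closing metathesis of 19 ⇐ chelation-controlled vinyl addition to keto aldehyde 18 ⇐ (S)-α-hydroxy-γ-butyrolactone 12 and the zinc reagent from 16.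
4. 11 ⇐ two invertive zinc-catalysed couplings of tert-butyl (S)-lactate triflate 2 (with 3, then with 7), then olefination.
5. Ring order: carbocycle first (metathesis, step 13), then the oxazine ring (cycloaddition, step 16), which is opened again in step 17.

Assumption: ring carbons are numbered as in the target (C1 C=O, C2 C–N, C3 =CH, C4 carbinol bearing the carboxybutyl chain, C5 CH–OH, C6 CH2) in all Why lines; 1, 3, 12 and 16 are bought.

**Side chain**

Step 1
Reactants: 1 tert-butyl (2S)-2-hydroxypropanoate (tert-butyl (S)-lactate)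
Product: 2 tert-butyl (2S)-2-{[(trifluoromethyl)sulfonyl]oxy}propanoate
Conditions: Tf2O, 2,6-lutidine, CH2Cl2, −78 → 0 °C
Reagents that add atoms: trifluoromethanesulfonic anhydride, O=S(=O)(OS(=O)(=O)C(F)(F)F)C(F)(F)F
Why: O-sulfonylation (triflate formation) of the secondary alcohol with a hindered base does not touch the C–O stereocentre.

Step 2
Reactants: 2 tert-butyl (2S)-2-{[(trifluoromethyl)sulfonyl]oxy}propanoate; 3 isobutylmagnesium chloride
Product: 4 tert-butyl (2S)-2,4-dimethylpentanoate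
Conditions: ZnCl2 (5 mol %), THF, 0 °C
Reagents that add atoms: none
Why: Zinc-catalysed sp3–sp3 cross-coupling of an α-triflyloxy ester with a Grignard reagent is an SN2 displacement by a zincate with clean inversion, so the purchased C–O centre becomes the C6 methyl centre of the side chain (descriptor stays S because the priorities change).

Step 3
Reactants: 4 tert-butyl (2S)-2,4-dimethylpentanoate
Product: 5 (2S)-2,4-dimethylpentan-1-ol
Conditions: LiAlH4, Et2O, 0 °C
Reagents that add atoms: none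
Why: Hydride reduction of the ester to the primary alcohol does not enolise the α-centre.

Step 4
Reactants: 5 (2S)-2,4-dimethylpentan-1-ol
Product: 6 (2S)-1-bromo-2,4-dimethylpentane
Conditions: PPh3, CBr4, CH2Cl2, 0 °C → rt
Reagents that add atoms: carbon tetrabromide, BrC(Br)(Br)Br
Why: Appel reaction substitutes only the primary carbinol carbon, so the neighbouring stereocentre is untouched.

Step 5
Reactants: 6 (2S)-1-bromo-2,4-dimethylpentane; 2 tert-butyl (2S)-2-{[(trifluoromethyl)sulfonyl]oxy}propanoate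
Product: 8 tert-butyl (2S,4S)-2,4,6-trimethylheptanoate, via Grignard reagent 7 (not isolated)
Conditions: Mg, THF, 50 °C; then 2, ZnCl2 (5 mol %), THF, 0 °C
Reagents that add atoms: none
Why: The same invertive zinc-catalysed triflate–Grignard cross-coupling sets the second methyl centre (C4 of the side chain) from a second lactate, giving the syn-1,3-dimethyl array.

Step 6
Reactants: 8 tert-butyl (2S,4S)-2,4,6-trimethylheptanoate
Product: 10 methyl (2E,4S,6S)-4,6,8-trimethylnon-2-enoate, via aldehyde 9 (not isolated)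
Conditions: iBu2AlH, CH2Cl2, −78 °C; MeOH; then Ph3P=CHCO2Me, −78 °C → rt
Reagents that add atoms: methyl (triphenylphosphoranylidene)acetate, COC(=O)C=P(c1ccccc1)(c1ccccc1)c1ccccc1
Why: Partial hydride reduction stops at the aluminium hemiacetal and the released α-branched aldehyde is trapped at once in a Wittig olefination with a stabilised ylide, which gives the E-enoate without epimerising C4.

Step 7
Reactants: 10 methyl (2E,4S,6S)-4,6,8-trimethylnon-2-enoate
Product: 11 (2E,4S,6S)-N-hydroxy-4,6,8-trimethylnon-2-enamide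
Conditions: NH2OH·HCl, KOH, MeOH, 0 °C → rt
Reagents that add atoms: hydroxylamine hydrochloride, NO.Cl
Why: Hydroxylaminolysis of the methyl ester gives the hydroxamic acid, and the γ-branched β-carbon disfavours conjugate addition.

**Ring and union**

Step 8
Reactants: 12 (3S)-3-hydroxydihydrofuran-2(3H)-one ((S)-α-hydroxy-γ-butyrolactone)
Product: 13 (3S)-3-(benzyloxy)dihydrofuran-2(3H)-one
Conditions: BnOC(=NH)CCl3, TfOH (cat.), CH2Cl2–cyclohexane, rt
Reagents that add atoms: benzyl 2,2,2-trichloroacetimidate, N=C(OCc1ccccc1)C(Cl)(Cl)Cl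
Why: Acid-catalysed O-benzylation with the imidate needs no base, so the enolisable α-centre of the lactone keeps its configuration.

Step 9
Reactants: 13 (3S)-3-(benzyloxy)dihydrofuran-2(3H)-one
Product: 14 S-ethyl (2S)-2-(benzyloxy)-4-hydroxybutanethioate
Conditions: AlMe3, EtSH, CH2Cl2, 0 °C → rt
Reagents that add atoms: ethanethiol, CCS
Why: The aluminium thiolate formed in the flask opens the lactone by acyl substitution to the ω-hydroxy thioester without touching C3.

Step 10
Reactants: 14 S-ethyl (2S)-2-(benzyloxy)-4-hydroxybutanethioate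
Product: 15 S-ethyl (2S)-2-(benzyloxy)-4-oxobutanethioate
Conditions: Dess–Martin periodinane, CH2Cl2, 0 °C → rt
Reagents that add atoms: none
Why: Dess–Martin oxidation of the primary alcohol gives the aldehyde (future C1) under neutral conditions and removes the hydroxyl that could relactonise.

Step 11
Reactants: 15 S-ethyl (2S)-2-(benzyloxy)-4-oxobutanethioate; 16 tert-butyl 5-bromopentanoate
Product: 18 tert-butyl (7S)-7-(benzyloxy)-6,9-dioxononanoate, via organozinc reagent 17 (not isolated)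
Conditions: 16, Zn, LiCl, THF, 50 °C; then 15, PdCl2(PPh3)2 (5 mol %), toluene, rt
Reagents that add atoms: none
Why: Fukuyama coupling (palladium-catalysed thioester–organozinc ketone synthesis) tolerates the aldehyde and the tert-butyl ester and does not epimerise the α-alkoxy centre.

Step 12
Reactants: 18 tert-butyl (7S)-7-(benzyloxy)-6,9-dioxononanoate
Product: 19 tert-butyl (6S,7S)-7-(benzyloxy)-6-ethenyl-6,9-dihydroxyundec-10-enoate (both C9 epimers)
Conditions: CH2=CHMgBr (3.5 equiv), THF, −78 °C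
Reagents that add atoms: vinylmagnesium bromide, C=C[Mg]Br
Why: Grignard addition under Cram chelate control: magnesium bridges the ketone and the α-benzyloxy oxygen, vinyl attacks C4 from the side of the C3 hydrogen, and the C4 carbinol is set with OH anti and chain syn to C3–OBn, while the aldehyde carbinol forms as both epimers that converge in step 14.

Step 13
Reactants: 19 tert-butyl (6S,7S)-7-(benzyloxy)-6-ethenyl-6,9-dihydroxyundec-10-enoate (both C9 epimers)
Product: 20 tert-butyl 5-[(1S,6S)-6-(benzyloxy)-1,4-dihydroxycyclohex-2-en-1-yl]pentanoate (both C4 epimers)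
Conditions: second-generation Grubbs catalyst (5 mol %), CH2Cl2, 40 °C
Reagents that add atoms: none
Why: Ring-closing olefin metathesis of the two terminal vinyl groups closes the six-membered carbocycle (C5=C6) with loss of ethene and touches no stereocentre.

Step 14
Reactants: 20 tert-butyl 5-[(1S,6S)-6-(benzyloxy)-1,4-dihydroxycyclohex-2-en-1-yl]pentanoate (both C4 epimers)
Product: 21 tert-butyl 5-[(1S,6S)-6-(benzyloxy)-1-hydroxy-4-oxocyclohex-2-en-1-yl]pentanoate
Conditions: MnO2, CH2Cl2, rt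
Reagents that add atoms: none
Why: Allylic oxidation with MnO2 takes only the secondary allylic alcohol, so both epimers give one enone and the tertiary alcohol stays.

Step 15
Reactants: 21 tert-butyl 5-[(1S,6S)-6-(benzyloxy)-1-hydroxy-4-oxocyclohex-2-en-1-yl]pentanoate
Product: 22 tert-butyl 5-[(1S,6S)-6-(benzyloxy)-1,4-bis(trimethylsilyloxy)cyclohexa-2,4-dien-1-yl]pentanoate
Conditions: Me3SiOTf, Et3N, CH2Cl2, −78 → 0 °C
Reagents that add atoms: trimethylsilyl trifluoromethanesulfonate, C[Si](C)(C)OS(=O)(=O)C(F)(F)F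
Why: Soft enolisation (silyl enol ether formation) can only take a C2 proton because C4 is quaternary, it gives the cross-conjugated 2-silyloxy diene without a free enolate that could expel the C3 benzyloxy group, and the tertiary alcohol is silylated at the same time.

Step 16
Reactants: 22 tert-butyl 5-[(1S,6S)-6-(benzyloxy)-1,4-bis(trimethylsilyloxy)cyclohexa-2,4-dien-1-yl]pentanoate; 11 (2E,4S,6S)-N-hydroxy-4,6,8-trimethylnon-2-enamide
Product: 24 tert-butyl 5-{8-(benzyloxy)-5,7-bis(trimethylsilyloxy)-3-[(2E,4S,6S)-4,6,8-trimethylnon-2-enoyl]-2-oxa-3-azabicyclo[2.2.2]oct-5-en-7-yl}pentanoate (N–O bridge on the face of the 7-silyloxy group and opposite the 8-benzyloxy group), via acylnitroso compound 23 (not isolated)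
Conditions: Bu4NIO4, CH2Cl2, −78 → 0 °C
Reagents that add atoms: none
Why: Acylnitroso hetero-Diels–Alder ([4+2]) reaction: periodate oxidises 11 to 23, which adds across C2/C5 of the diene with nitrogen at the nucleophilic C2 terminus and from the face opposite the C3 benzyloxy group and the C4 alkyl chain, so the new C5–O bond is cis to the C4 oxygen and the amide C–N bond is made in the same step.

Step 17
Reactants: 24 the cycloadduct of step 16
Product: 25 tert-butyl 5-[(1S,2S,5S,6S)-6-(benzyloxy)-1,2-dihydroxy-4-oxo-5-{[(2E,4S,6S)-4,6,8-trimethylnon-2-enoyl]amino}cyclohexyl]pentanoate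
Conditions: Mo(CO)6, MeCN–H2O (15:1), 80 °C
Reagents that add atoms: none
Why: Reductive N–O cleavage with Mo(CO)6 frees the amide N–H and the C5 hydroxyl with retention, and the wet medium hydrolyses the silyl enol ether to the C1 ketone and the silyl ether to the tertiary alcohol.

Step 18
Reactants: 25 the amido hydroxy ketone of step 17
Product: 26 tert-butyl 5-[(1R,6S)-1,6-dihydroxy-4-oxo-3-{[(2E,4S,6S)-4,6,8-trimethylnon-2-enoyl]amino}cyclohex-2-en-1-yl]pentanoate
Conditions: DBU, CH2Cl2, 0 °C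
Reagents that add atoms: none
Why: E1cB elimination: the acidic α-amido ketone proton at C2 is removed and the β-benzyloxy group at C3 leaves, giving the conjugated enamide, erasing the relay centre at C3 and leaving C4 and C5 as set.

Step 19
Reactants: 26 the tert-butyl ester of step 18
Product: 27 salternamide E, 5-[(1R,6S)-1,6-dihydroxy-4-oxo-3-{[(2E,4S,6S)-4,6,8-trimethylnon-2-enoyl]amino}cyclohex-2-en-1-yl]pentanoic acid
Conditions: CF3CO2H–CH2Cl2 (1:4), 0 °C
Reagents that add atoms: none
Why: Acidolysis of the tert-butyl ester (E1 loss of 2-methylpropene) at low temperature frees the acid without a basic step that could dehydrate the β-hydroxy ketone.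

**Compound list**

1 | tert-butyl (2S)-2-hydroxypropanoate | C[C@H](O)C(=O)OC(C)(C)C | starting material
2 | tert-butyl (2S)-2-{[(trifluoromethyl)sulfonyl]oxy}propanoate | C[C@H](OS(=O)(=O)C(F)(F)F)C(=O)OC(C)(C)C | intermediate
3 | isobutylmagnesium chloride | CC(C)C[Mg]Cl | starting material
4 | tert-butyl (2S)-2,4-dimethylpentanoate | CC(C)C[C@H](C)C(=O)OC(C)(C)C | intermediate
5 | (2S)-2,4-dimethylpentan-1-ol | CC(C)C[C@H](C)CO | intermediate
6 | (2S)-1-bromo-2,4-dimethylpentane | CC(C)C[C@H](C)CBr | intermediate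
7 | [(2S)-2,4-dimethylpentyl]magnesium bromide | CC(C)C[C@H](C)C[Mg]Br | intermediate
8 | tert-butyl (2S,4S)-2,4,6-trimethylheptanoate | CC(C)C[C@H](C)C[C@H](C)C(=O)OC(C)(C)C | intermediate
9 | (2S,4S)-2,4,6-trimethylheptanal | CC(C)C[C@H](C)C[C@H](C)C=O | intermediate
10 | methyl (2E,4S,6S)-4,6,8-trimethylnon-2-enoate | CC(C)C[C@H](C)C[C@H](C)/C=C/C(=O)OC | intermediate
11 | (2E,4S,6S)-N-hydroxy-4,6,8-trimethylnon-2-enamide | CC(C)C[C@H](C)C[C@H](C)/C=C/C(=O)NO | intermediate
12 | (3S)-3-hydroxydihydrofuran-2(3H)-one | O=C1OCC[C@@H]1O | starting material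
13 | (3S)-3-(benzyloxy)dihydrofuran-2(3H)-one | O=C1OCC[C@@H]1OCc1ccccc1 | intermediate
14 | S-ethyl (2S)-2-(benzyloxy)-4-hydroxybutanethioate | OCC[C@H](OCc1ccccc1)C(=O)SCC | intermediate
15 | S-ethyl (2S)-2-(benzyloxy)-4-oxobutanethioate | O=CC[C@H](OCc1ccccc1)C(=O)SCC | intermediate
16 | tert-butyl 5-bromopentanoate | BrCCCCC(=O)OC(C)(C)C | starting material
17 | (5-tert-butoxy-5-oxopentyl)zinc bromide | Br[Zn]CCCCC(=O)OC(C)(C)C | intermediate
18 | tert-butyl (7S)-7-(benzyloxy)-6,9-dioxononanoate | O=CC[C@H](OCc1ccccc1)C(=O)CCCCC(=O)OC(C)(C)C | intermediate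
19 | tert-butyl (6S,7S)-7-(benzyloxy)-6-ethenyl-6,9-dihydroxyundec-10-enoate (both C9 epimers) | C=CC(O)C[C@H](OCc1ccccc1)[C@](O)(CCCCC(=O)OC(C)(C)C)C=C | intermediate
20 | tert-butyl 5-[(1S,6S)-6-(benzyloxy)-1,4-dihydroxycyclohex-2-en-1-yl]pentanoate (both C4 epimers) | OC1C[C@H](OCc2ccccc2)[C@](O)(CCCCC(=O)OC(C)(C)C)C=C1 | intermediate
21 | tert-butyl 5-[(1S,6S)-6-(benzyloxy)-1-hydroxy-4-oxocyclohex-2-en-1-yl]pentanoate | O=C1C[C@H](OCc2ccccc2)[C@](O)(CCCCC(=O)OC(C)(C)C)C=C1 | intermediate
22 | tert-butyl 5-[(1S,6S)-6-(benzyloxy)-1,4-bis(trimethylsilyloxy)cyclohexa-2,4-dien-1-yl]pentanoate | C[Si](C)(C)OC1=C[C@H](OCc2ccccc2)[C@](O[Si](C)(C)C)(CCCCC(=O)OC(C)(C)C)C=C1 | intermediate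
23 | (2E,4S,6S)-4,6,8-trimethyl-1-nitrosonon-2-en-1-one (acylnitroso compound) | CC(C)C[C@H](C)C[C@H](C)/C=C/C(=O)N=O | intermediate
24 | tert-butyl 5-{8-(benzyloxy)-5,7-bis(trimethylsilyloxy)-3-[(2E,4S,6S)-4,6,8-trimethylnon-2-enoyl]-2-oxa-3-azabicyclo[2.2.2]oct-5-en-7-yl}pentanoate (C7 and C8 as C1 and C6 of 22; N–O bridge syn to 7-OSiMe3, anti to 8-OBn) | CC(C)C[C@H](C)C[C@H](C)/C=C/C(=O)N1O[C@H]2C=C(O[Si](C)(C)C)[C@@H]1[C@H](OCc3ccccc3)[C@]2(O[Si](C)(C)C)CCCCC(=O)OC(C)(C)C | intermediate
25 | tert-butyl 5-[(1S,2S,5S,6S)-6-(benzyloxy)-1,2-dihydroxy-4-oxo-5-{[(2E,4S,6S)-4,6,8-trimethylnon-2-enoyl]amino}cyclohexyl]pentanoate | CC(C)C[C@H](C)C[C@H](C)/C=C/C(=O)N[C@H]1[C@H](OCc2ccccc2)[C@](O)(CCCCC(=O)OC(C)(C)C)[C@@H](O)CC1=O | intermediate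
26 | tert-butyl 5-[(1R,6S)-1,6-dihydroxy-4-oxo-3-{[(2E,4S,6S)-4,6,8-trimethylnon-2-enoyl]amino}cyclohex-2-en-1-yl]pentanoate | CC(C)C[C@H](C)C[C@H](C)/C=C/C(=O)NC1=C[C@](O)(CCCCC(=O)OC(C)(C)C)[C@@H](O)CC1=O | intermediate
27 | salternamide E | CC(C)C[C@H](C)C[C@H](C)/C=C/C(=O)NC1=C[C@](O)(CCCCC(=O)O)[C@@H](O)CC1=O | target

**Step count**

Total: 19 steps. Longest linear sequence: 12 steps (12 → 27, steps 8–19); the side chain (steps 1–7) joins at step 16.

**Steps most likely to fail, with fallbacks**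

Step 16 (face and regiochemistry of the cycloaddition, competing nitroso aldol). The fallback sets out from enone 21, takes its nitrogen from 11, and comes back to the route at 27. Oxygen and nitrogen are brought in one after the other without a cycloaddition. PhB(OH)2 with a catalytic achiral amine delivers oxygen from the boronate on the C4 hydroxyl to C5 of 21 (intramolecular oxa-Michael addition, aqueous H2O2 work-up) and gives cis-diol ketone F1. 2,2-Dimethoxypropane with TsOH gives acetonide F2. DBU expels benzyl alcohol and gives enone acetonide F3. I2 in pyridine gives iodoenone acetonide F4. TiCl3 reduces 11 to the primary amide (2E,4S,6S)-4,6,8-trimethylnon-2-enamide F5, which is coupled with F4 (CuI, N,N′-dimethylethylenediamine, K2CO3, toluene, 60 °C) to give enamide acetonide F6. The acid of step 19, used wet, removes acetonide and tert-butyl ester and gives 27.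

Step 12 (chelation control at C4 and double addition in one pot). The fallback sets out from 18 and comes back at 20. The two additions are separated. One equivalent of CH2=CHMgBr at −78 °C takes only the aldehyde and gives hydroxy ketone F7. tBuMe2SiCl with imidazole gives silyl ether F8. The ketone is complexed with MgBr2·OEt2 in CH2Cl2 before CH2=CHMgBr is added, which enforces the chelate, and gives tertiary alcohol F9. Ring-closing metathesis gives silyl-protected cyclohexene F10, and Bu4NF returns diol 20.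

Step 18 (loss of benzyl alcohol against dehydration at C5 or retro-aldol). The fallback sets out from 25 and comes back at 27. The C5 hydroxyl is first capped with Et3SiCl and imidazole to give triethylsilyl ether F11, so that only the benzyloxy group can leave. DBU then gives enamide silyl ether F12, and the acid of step 19 removes the silyl ether together with the tert-butyl ester to give 27.

**Further compounds**

F1 | step 16 | tert-butyl 5-[(1S,2S,6S)-6-(benzyloxy)-1,2-dihydroxy-4-oxocyclohexyl]pentanoate | O=C1C[C@H](OCc2ccccc2)[C@](O)(CCCCC(=O)OC(C)(C)C)[C@@H](O)C1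
F2 | step 16 | acetonide of F1 (2,2-dimethyl-1,3-dioxolane across the two cis hydroxyls) | O=C1C[C@H](OCc2ccccc2)[C@@]3(CCCCC(=O)OC(C)(C)C)OC(C)(C)O[C@H]3C1
F3 | step 16 | acetonide of tert-butyl 5-[(1R,6S)-1,6-dihydroxy-4-oxocyclohex-2-en-1-yl]pentanoate | O=C1C=C[C@@]3(CCCCC(=O)OC(C)(C)C)OC(C)(C)O[C@H]3C1
F4 | step 16 | acetonide of tert-butyl 5-[(1R,6S)-1,6-dihydroxy-3-iodo-4-oxocyclohex-2-en-1-yl]pentanoate | O=C1C(I)=C[C@@]3(CCCCC(=O)OC(C)(C)C)OC(C)(C)O[C@H]3C1
F5 | step 16 | (2E,4S,6S)-4,6,8-trimethylnon-2-enamide | CC(C)C[C@H](C)C[C@H](C)/C=C/C(=O)N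
F6 | step 16 | acetonide of 26 (across the C4 and C5 hydroxyls) | CC(C)C[C@H](C)C[C@H](C)/C=C/C(=O)NC1=C[C@@]3(CCCCC(=O)OC(C)(C)C)OC(C)(C)O[C@H]3CC1=O
F7 | step 12 | tert-butyl (7S)-7-(benzyloxy)-9-hydroxy-6-oxoundec-10-enoate (both C9 epimers) | C=CC(O)C[C@H](OCc1ccccc1)C(=O)CCCCC(=O)OC(C)(C)C
F8 | step 12 | tert-butyl (7S)-7-(benzyloxy)-9-[(tert-butyldimethylsilyl)oxy]-6-oxoundec-10-enoate | C=CC(O[Si](C)(C)C(C)(C)C)C[C@H](OCc1ccccc1)C(=O)CCCCC(=O)OC(C)(C)C
F9 | step 12 | tert-butyl (6S,7S)-7-(benzyloxy)-9-[(tert-butyldimethylsilyl)oxy]-6-ethenyl-6-hydroxyundec-10-enoate | C=CC(O[Si](C)(C)C(C)(C)C)C[C@H](OCc1ccccc1)[C@](O)(CCCCC(=O)OC(C)(C)C)C=C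
F10 | step 12 | tert-butyl 5-[(1S,6S)-6-(benzyloxy)-4-[(tert-butyldimethylsilyl)oxy]-1-hydroxycyclohex-2-en-1-yl]pentanoate | CC(C)(C)[Si](C)(C)OC1C[C@H](OCc2ccccc2)[C@](O)(CCCCC(=O)OC(C)(C)C)C=C1
F11 | step 18 | triethylsilyl ether of 25 (on the secondary C5 hydroxyl) | CC(C)C[C@H](C)C[C@H](C)/C=C/C(=O)N[C@H]1[C@H](OCc2ccccc2)[C@](O)(CCCCC(=O)OC(C)(C)C)[C@@H](O[Si](CC)(CC)CC)CC1=O
F12 | step 18 | triethylsilyl ether of 26 (on the secondary C5 hydroxyl) | CC(C)C[C@H](C)C[C@H](C)/C=C/C(=O)NC1=C[C@](O)(CCCCC(=O)OC(C)(C)C)[C@@H](O[Si](CC)(CC)CC)CC1=O
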